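**Plan**

1. Cuts: the C2 angelate and C20 acetate come off first. The Δ7 alkene with its 9α-H is traced (allylic diazene retro-ene) to a Δ8 alkene with a 7β-oxygen. C5–C10 and C6–C7 are then cut together, followed by C9–C10 and the C20–O–C7 ester bond.
2. Enabling feature: C20 is an oxidised carbon on C10 and lies 1,4 to C7 across ring B. An O link C20(=O)–O–C7 therefore closes C7=C8(C17)–C9=C10 into a 2-pyrone, a locked s-cis diene, tethered through C1–C4 to the C5=C6 vinyl group on the C4 gem-dimethyl carbon.
3. Forward: ester fragment A (C20, C10, C1–C6) and enone fragment B (C7–C9, C11–C17) are joined at C9–C10 and the pyrone (temporary ring) is closed. One intramolecular Diels–Alder reaction closes ring A and ring B together. The lactone bridge is reduced open, C7–O is spent in a reductive 1,3-transposition, and the angelate goes on last.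
4. Stereochemistry: C2 from (R)-5-(hydroxymethyl)butyrolactone, C3 by Felkin–Anh reverse prenylation, C13 from (R)-linalool. C5 and C10 (and a temporary C7) come from the cycloaddition under control of the C2/C3 cis-dioxolane. C9 is set by suprafacial hydrogen transfer from C7.

Key step: step 11

Remark: positions are given in labdane numbering of the target (ring A = C1–C5 and C10, ring B = C5–C10, C20 on C10 is β); commercial (R)-(−)-linalool is assumed enantiopure because it alone fixes C13, and the isomer mixtures formed at C9, C10 and C8=C9 before the pyrone converge there.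

**Route**

Step 1
Reactants: 1 (5R)-5-(hydroxymethyl)oxolan-2-one
Product: 2 (2R)-5-oxooxolane-2-carbaldehyde
Conditions: Dess–Martin periodinane, CH2Cl2, 0 °C to rt; used crude
Reagents that add atoms: none
Why: Dess–Martin oxidation of the primary alcohol under non-basic conditions should give the aldehyde without epimerising the α-oxygenated centre (future C2).

Step 2
Reactants: 2 (2R)-5-oxooxolane-2-carbaldehyde
Product: 4 (5R)-5-[(1S)-1-hydroxy-2,2-dimethylbut-3-en-1-yl]oxolan-2-one, via pinacol boronate ester 3 (not isolated)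
Conditions: 3-methylbut-2-enylboronic acid pinacol ester, 4 Å MS, toluene, rt to 40 °C; then H2O work-up
Reagents that add atoms: 3-methylbut-2-enylboronic acid pinacol ester, CC(C)=CCB1OC(C)(C)C(C)(C)O1
Why: Allylboration through a closed chair transition state attacks with the γ-carbon (reverse prenylation, creating the C4 quaternary carbon with its vinyl group), and the α-oxygenated aldehyde should react in the Felkin–Anh sense so that the new C3 carbinol is anti (erythro) to C2–O.

Step 3
Reactants: 4 (5R)-5-[(1S)-1-hydroxy-2,2-dimethylbut-3-en-1-yl]oxolan-2-one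
Product: 6 methyl 3-[(4R,5S)-2,2-dimethyl-5-(2-methylbut-3-en-2-yl)-1,3-dioxolan-4-yl]propanoate (fragment A), via dihydroxy ester 5 (not isolated)
Conditions: MeOH, 2,2-dimethoxypropane, p-TsOH (cat.), rt
Reagents that add atoms: methanol, CO; 2,2-dimethoxypropane, COC(C)(C)OC
Why: Acid-catalysed methanolysis of the γ-lactone (transesterification) should be driven forward by trapping the erythro 1,2-diol as the cis-dioxolane (ketalisation), which leaves C10 as an enolisable ester α-carbon and changes no stereocentre.

Step 4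
Reactants: 7 (R)-(−)-linalool
Product: 8 {[(3R)-3,7-dimethylocta-1,6-dien-3-yl]oxy}triethylsilane
Conditions: TESOTf, 2,6-lutidine, CH2Cl2, −78 to 0 °C
Reagents that add atoms: triethylsilyl trifluoromethanesulfonate, CC[Si](CC)(CC)OS(=O)(=O)C(F)(F)F
Why: Silylation with a silyl triflate and a hindered base is the standard way to protect a tertiary allylic alcohol and should not ionise it.

Step 5
Reactants: 8 {[(3R)-3,7-dimethylocta-1,6-dien-3-yl]oxy}triethylsilane
Product: 10 (4R)-4-methyl-4-(triethylsilyloxy)hex-5-enal, via ozonide 9 (not isolated)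
Conditions: O3, CH2Cl2, −78 °C (Sudan Red 7B end point); then PPh3, −78 °C to rt
Reagents that add atoms: ozone, [O-][O+]=O
Why: Ozonolysis with reductive work-up should cleave the electron-rich trisubstituted alkene well before the hindered, inductively deactivated vinyl group next to the silyloxy carbon, so the aldehyde carbon that becomes C9 is unmasked.

Step 6
Reactants: 10 (4R)-4-methyl-4-(triethylsilyloxy)hex-5-enal
Product: 11 (6R)-2,6-dimethyl-6-(triethylsilyloxy)octa-1,7-dien-3-ol (both C3 epimers)
Conditions: isopropenylmagnesium bromide, THF, −78 to 0 °C; then H2O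
Reagents that add atoms: isopropenylmagnesium bromide, C=C(C)[Mg]Br
Why: Grignard addition to the aldehyde brings in C7, C8 and C17, and the new carbinol centre is unimportant because it is oxidised in the next step.

Step 7
Reactants: 11 (6R)-2,6-dimethyl-6-(triethylsilyloxy)octa-1,7-dien-3-ol
Product: 12 (6R)-2,6-dimethyl-6-(triethylsilyloxy)octa-1,7-dien-3-one (fragment B)
Conditions: Dess–Martin periodinane, CH2Cl2, 0 °C to rt
Reagents that add atoms: none
Why: Dess–Martin oxidation of the secondary allylic alcohol should give the isopropenyl ketone without touching the silyl ether or the alkenes.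

Step 8
Reactants: 6 methyl 3-[(4R,5S)-2,2-dimethyl-5-(2-methylbut-3-en-2-yl)-1,3-dioxolan-4-yl]propanoate; 12 (6R)-2,6-dimethyl-6-(triethylsilyloxy)octa-1,7-dien-3-one
Product: 14 methyl 2-{[(4R,5S)-2,2-dimethyl-5-(2-methylbut-3-en-2-yl)-1,3-dioxolan-4-yl]methyl}-3-hydroxy-6-methyl-3-(prop-1-en-2-yl)-6-(triethylsilyloxy)oct-7-enoate (6R; mixture at C2 and C3), via lithium enolate 13 (not isolated)
Conditions: lithium diisopropylamide, THF, −78 °C; anhydrous CeCl3; then 12, −78 °C; AcOH quench at −78 °C
Reagents that add atoms: none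
Why: Aldol-type 1,2-addition of the ester enolate to the ketone forms the C9–C10 bond, with CeCl3 and a cold acidic quench chosen to suppress conjugate addition, proton transfer and retro-aldol; the two new centres are lost again at the pyrone stage.

Step 9
Reactants: 14 β-hydroxy ester (tertiary allylic alcohol)
Product: 15 methyl 2-{[(4R,5S)-2,2-dimethyl-5-(2-methylbut-3-en-2-yl)-1,3-dioxolan-4-yl]methyl}-4-methyl-3-[(3R)-3-methyl-3-(triethylsilyloxy)pent-4-en-1-yl]-5-oxopent-3-enoate (E/Z mixture)
Conditions: pyridinium chlorochromate (C5H5NH)(CrO3Cl), NaOAc, 4 Å MS, CH2Cl2, rt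
Reagents that add atoms: pyridinium chlorochromate, c1cc[nH+]cc1.[O-][Cr](=O)(=O)Cl
Why: Babler–Dauben oxidative transposition (chromate ester, [3,3] shift to the terminal carbon, oxidation) should turn the tertiary isopropenyl carbinol into the transposed enal, placing the aldehyde oxygen on C7 and the alkene at C8=C9.

Step 10
Reactants: 15 enal ester
Product: 16 3-{[(4R,5S)-2,2-dimethyl-5-(2-methylbut-3-en-2-yl)-1,3-dioxolan-4-yl]methyl}-5-methyl-4-[(3R)-3-methyl-3-(triethylsilyloxy)pent-4-en-1-yl]-2H-pyran-2-one
Conditions: DBU (0.2 equiv), toluene, 60 °C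
Reagents that add atoms: none
Why: Base removes the doubly activated C10–H to give a dienolate whose oxygen on C7 attacks the methyl ester (6-exo-trig acyl substitution, lactonisation of a 5-oxo-enoate), and because the dienolate geometry equilibrates both alkene isomers should converge on the aromatic-stabilised 2-pyrone.

Step 11
Reactants: 16 tethered 2-pyrone
Product: 17 2α,3α-(isopropylidenedioxy)-13R-(triethylsilyloxy)-5α-labda-8,14-dien-20-oic acid 20,7β-lactone (2-oxabicyclo[2.2.2]octene lactone bridging C10 and C7 on the β face; rings A and B trans-fused)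
Conditions: toluene (0.01 M), BHT (cat.), 120 °C, sealed tube
Reagents that add atoms: none
Why: Heating should bring about a concerted, suprafacial [4+2] cycloaddition in which the 2-pyrone (diene C7=C8–C9=C10, held s-cis by the O–C20(=O) bridge) adds the unactivated C5=C6 vinyl group, forming C5–C10 and C6–C7 and leaving C8=C9 and an intact C20–O–C7 lactone. The closest known reaction type is the intramolecular Diels–Alder reaction of 2-pyrones carrying a tethered unactivated alkene, which gives isolable 2-oxabicyclo[2.2.2]oct-5-en-3-ones when run below the temperature of CO2 extrusion. Ring A closes as a six-membered carbocycle over the four-atom tether C1–C4 attached to the diene terminus C10 (fused mode, chair-like tether), and ring B closes as the cyclohexene of the bicyclo[2.2.2]octene, with the pyrone surviving as the lactone bridge. C10 and C7 are tied to each other by that bridge (C20 and the C7 oxygen both β); C5 is set relative to C10 by the arrangement that places C4 and its geminal methyl groups over the lactone carbonyl and not over C9 and its side chain (trans ring fusion, H5 α); and the absolute sense of all three follows from the C2/C3 cis-dioxolane, which fits the chair tether only with C2–O equatorial and C3–O axial on the α face, since the alternative puts C2–O syn-axial to C20 and the C4 β-methyl. The step needs this exo-type selectivity, π-facial selectivity and a cycloaddition that is faster than decarboxylation of the adduct; the C4 gem-dimethyl group and the dioxolane ring (reactive-rotamer effect), the C9 substituent and the α-face diol should secure them, while the side-chain vinyl group could reach the diene only through a strained bridgehead-alkene geometry and should stay out.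

Step 12
Reactants: 17 bridged lactone
Product: 18 2α,3α-(isopropylidenedioxy)-13R-(triethylsilyloxy)-5α-labda-8,14-diene-7β,20-diol
Conditions: LiAlH4, THF, 0 °C to rt; then H2O, aq NaOH
Reagents that add atoms: none
Why: Hydride reduction of the strained lactone opens the temporary bridge to the C20 primary alcohol and the 7β allylic alcohol without touching any stereocentre.

Step 13
Reactants: 18 7β,20-diol
Product: 19 7β-hydroxy-2α,3α-(isopropylidenedioxy)-13R-(triethylsilyloxy)-5α-labda-8,14-dien-20-yl acetate
Conditions: AcCl (1.1 equiv), 2,4,6-collidine, CH2Cl2, −78 °C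
Reagents that add atoms: acetyl chloride, CC(=O)Cl
Why: Acetyl chloride with a hindered pyridine base at low temperature is a known primary-selective acylation and should acetylate the C20 primary alcohol ahead of the secondary allylic C7 alcohol.

Step 14
Reactants: 19 7β-hydroxy C20 acetate
Product: 22 2α,3α-(isopropylidenedioxy)-13R-(triethylsilyloxy)labda-7,14-dien-20-yl acetate (5α-H and 9α-H), via allylic hydrazide 20 (not isolated), via allylic diazene 21 (not isolated)
Conditions: PPh3, DEAD, 2-nitrobenzenesulfonylhydrazide, THF, −30 °C; then 23 °C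
Reagents that add atoms: none
Why: Mitsunobu displacement of the 7β allylic alcohol by the sulfonylhydrazide with inversion, loss of sulfinic acid and retro-ene loss of N2 from the 7α diazene (Myers reductive 1,3-transposition) should deliver hydrogen suprafacially to the α face of C9 and move the alkene to C7=C8, which sets C9 with the side chain β.

Step 15
Reactants: 22 protected Δ7 acetate
Product: 23 2α,3α,13R-trihydroxylabda-7,14-dien-20-yl acetate
Conditions: AcOH–H2O (4:1), 40 °C
Reagents that add atoms: none
Why: Mild aqueous acid hydrolysis should remove the cis-fused ketal and the triethylsilyl ether together while leaving the acetate, the Δ7 alkene and the tertiary allylic alcohol intact.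

Step 16
Reactants: 23 triol acetate
Product: 24 20-acetoxy-2α-[(Z)-2-methylbut-2-enoyloxy]labda-7,14-diene-3α,13R-diol (target; 2R,3S,5R,9S,10S,13R)
Conditions: angelic acid, 2,4,6-trichlorobenzoyl chloride, Et3N, toluene, rt; then 23, 75 °C (no DMAP)
Reagents that add atoms: angelic acid, C/C=C(/C)C(=O)O
Why: Yamaguchi esterification through the preformed mixed anhydride, run without a nucleophilic catalyst to keep the Z geometry, should acylate the equatorial C2 hydroxyl, because the C3 hydroxyl is axial and neopentylic and the C13 hydroxyl is tertiary.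

**Compound list**

1 | (5R)-5-(hydroxymethyl)oxolan-2-one | O=C1CC[C@H](CO)O1 | starting material
2 | (2R)-5-oxooxolane-2-carbaldehyde | O=C1CC[C@H](C=O)O1 | intermediate
3 | (5R)-5-{(1S)-2,2-dimethyl-1-[(4,4,5,5-tetramethyl-1,3,2-dioxaborolan-2-yl)oxy]but-3-en-1-yl}oxolan-2-one | C=CC(C)(C)[C@H](OB2OC(C)(C)C(C)(C)O2)[C@H]1CCC(=O)O1 | intermediate
4 | (5R)-5-[(1S)-1-hydroxy-2,2-dimethylbut-3-en-1-yl]oxolan-2-one | C=CC(C)(C)[C@H](O)[C@H]1CCC(=O)O1 | intermediate
5 | methyl (4R,5S)-4,5-dihydroxy-6,6-dimethyloct-7-enoate | COC(=O)CC[C@@H](O)[C@@H](O)C(C)(C)C=C | intermediate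
6 | methyl 3-[(4R,5S)-2,2-dimethyl-5-(2-methylbut-3-en-2-yl)-1,3-dioxolan-4-yl]propanoate (fragment A) | COC(=O)CC[C@H]1OC(C)(C)O[C@H]1C(C)(C)C=C | intermediate
7 | (R)-(−)-linalool, (3R)-3,7-dimethylocta-1,6-dien-3-ol | C=C[C@](C)(O)CCC=C(C)C | starting material
8 | {[(3R)-3,7-dimethylocta-1,6-dien-3-yl]oxy}triethylsilane | C=C[C@](C)(O[Si](CC)(CC)CC)CCC=C(C)C | intermediate
9 | 3,3-dimethyl-5-[(3R)-3-methyl-3-(triethylsilyloxy)pent-4-en-1-yl]-1,2,4-trioxolane (ozonide) | C=C[C@](C)(O[Si](CC)(CC)CC)CCC1OOC(C)(C)O1 | intermediate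
10 | (4R)-4-methyl-4-(triethylsilyloxy)hex-5-enal | C=C[C@](C)(O[Si](CC)(CC)CC)CCC=O | intermediate
11 | (6R)-2,6-dimethyl-6-(triethylsilyloxy)octa-1,7-dien-3-ol (both C3 epimers) | C=C[C@](C)(O[Si](CC)(CC)CC)CCC(O)C(C)=C | intermediate
12 | (6R)-2,6-dimethyl-6-(triethylsilyloxy)octa-1,7-dien-3-one (fragment B) | C=C[C@](C)(O[Si](CC)(CC)CC)CCC(=O)C(C)=C | intermediate
13 | lithium enolate of 6 | COC(O[Li])=CC[C@H]1OC(C)(C)O[C@H]1C(C)(C)C=C | intermediate
14 | methyl 2-{[(4R,5S)-2,2-dimethyl-5-(2-methylbut-3-en-2-yl)-1,3-dioxolan-4-yl]methyl}-3-hydroxy-6-methyl-3-(prop-1-en-2-yl)-6-(triethylsilyloxy)oct-7-enoate (6R; mixture at C2 and C3) | COC(=O)C(C[C@H]1OC(C)(C)O[C@H]1C(C)(C)C=C)C(O)(C(C)=C)CC[C@@](C)(O[Si](CC)(CC)CC)C=C | intermediate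
15 | methyl 2-{[(4R,5S)-2,2-dimethyl-5-(2-methylbut-3-en-2-yl)-1,3-dioxolan-4-yl]methyl}-4-methyl-3-[(3R)-3-methyl-3-(triethylsilyloxy)pent-4-en-1-yl]-5-oxopent-3-enoate (E/Z mixture) | COC(=O)C(C[C@H]1OC(C)(C)O[C@H]1C(C)(C)C=C)C(CC[C@@](C)(O[Si](CC)(CC)CC)C=C)=C(C)C=O | intermediate
16 | 3-{[(4R,5S)-2,2-dimethyl-5-(2-methylbut-3-en-2-yl)-1,3-dioxolan-4-yl]methyl}-5-methyl-4-[(3R)-3-methyl-3-(triethylsilyloxy)pent-4-en-1-yl]-2H-pyran-2-one | C=CC(C)(C)[C@@H]1OC(C)(C)O[C@@H]1CC2=C(CC[C@@](C)(O[Si](CC)(CC)CC)C=C)C(C)=COC2=O | intermediate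
17 | 2α,3α-(isopropylidenedioxy)-13R-(triethylsilyloxy)-5α-labda-8,14-dien-20-oic acid 20,7β-lactone | C=C[C@](C)(O[Si](CC)(CC)CC)CCC1=C(C)[C@@H]3C[C@H]2C(C)(C)[C@@H]4OC(C)(C)O[C@@H]4C[C@]12C(=O)O3 | intermediate
18 | 2α,3α-(isopropylidenedioxy)-13R-(triethylsilyloxy)-5α-labda-8,14-diene-7β,20-diol | C=C[C@](C)(O[Si](CC)(CC)CC)CCC1=C(C)[C@@H](O)C[C@H]2C(C)(C)[C@@H]3OC(C)(C)O[C@@H]3C[C@]12CO | intermediate
19 | 7β-hydroxy-2α,3α-(isopropylidenedioxy)-13R-(triethylsilyloxy)-5α-labda-8,14-dien-20-yl acetate | C=C[C@](C)(O[Si](CC)(CC)CC)CCC1=C(C)[C@@H](O)C[C@H]2C(C)(C)[C@@H]3OC(C)(C)O[C@@H]3C[C@]12COC(C)=O | intermediate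
20 | 7α-[1-(2-nitrobenzenesulfonyl)hydrazin-1-yl]-2α,3α-(isopropylidenedioxy)-13R-(triethylsilyloxy)-5α-labda-8,14-dien-20-yl acetate | C=C[C@](C)(O[Si](CC)(CC)CC)CCC1=C(C)[C@H](N(N)S(=O)(=O)c4ccccc4[N+](=O)[O-])C[C@H]2C(C)(C)[C@@H]3OC(C)(C)O[C@@H]3C[C@]12COC(C)=O | intermediate
21 | 7α-diazenyl-2α,3α-(isopropylidenedioxy)-13R-(triethylsilyloxy)-5α-labda-8,14-dien-20-yl acetate | C=C[C@](C)(O[Si](CC)(CC)CC)CCC1=C(C)[C@H](N=N)C[C@H]2C(C)(C)[C@@H]3OC(C)(C)O[C@@H]3C[C@]12COC(C)=O | intermediate
22 | 2α,3α-(isopropylidenedioxy)-13R-(triethylsilyloxy)labda-7,14-dien-20-yl acetate | C=C[C@](C)(O[Si](CC)(CC)CC)CC[C@H]1C(C)=CC[C@H]2C(C)(C)[C@@H]3OC(C)(C)O[C@@H]3C[C@]12COC(C)=O | intermediate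
23 | 2α,3α,13R-trihydroxylabda-7,14-dien-20-yl acetate | C=C[C@](C)(O)CC[C@H]1C(C)=CC[C@H]2C(C)(C)[C@H](O)[C@H](O)C[C@]12COC(C)=O | intermediate
24 | 20-acetoxy-2α-[(Z)-2-methylbut-2-enoyloxy]labda-7,14-diene-3α,13R-diol | C=C[C@](C)(O)CC[C@H]1C(C)=CC[C@H]2C(C)(C)[C@H](O)[C@H](OC(=O)/C(C)=C\C)C[C@]12COC(C)=O | target

**Totals**

Total step count: 16.
Longest linear sequence: 13 steps (from 7 through steps 4 to 16); the branch from 1 (steps 1 to 3) joins at step 8.

**Steps most likely to fail**

Step 11. The fully alkylated pyrone may add the unactivated vinyl group too slowly below the temperature at which the bridged lactone extrudes CO2 (which would lose C20), and the tether may partly adopt the endo arrangement. The fallback puts an iodine atom in place of the C17 methyl group on the pyrone, which makes the diene more reactive, and exchanges it for methyl after the cycloaddition. It sets out from aldehyde 10 (with enolate 13 from ester 6) and comes back at 17. Vinylmagnesium bromide adds to 10 to give the allylic alcohol F1, Dess–Martin oxidation gives the vinyl ketone F2, and I2 with pyridine in CH2Cl2 gives the α-iodo enone F3. Addition of enolate 13 under the conditions of step 8 gives the iodo hydroxy ester F4, oxidative transposition as in step 9 gives the iodo enal F5, and DBU closes the 5-iodopyrone F6. Heating F6 in toluene at about 100 °C should give the iodo lactone F7. Stille coupling of F7 with Me4Sn (Pd(PPh3)4, CuI, DMF, 60 °C) then replaces iodine by the C17 methyl group to give 17.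

Step 8. The enolate may add in the conjugate sense to the β-unsubstituted enone, or simply take a proton from the enolisable ketone, and the adduct may revert by retro-aldol on warming. The fallback changes the nucleophile to a Reformatsky reagent. It sets out from ester 6 and comes back at 14. Enolate 13 is brominated with CBr4 at −78 °C to give the α-bromo ester F8. Activated Zn dust in THF then generates the zinc enolate of F8 in the presence of enone 12; this enolate is far less basic and adds to the ketone carbonyl, giving 14 after aqueous work-up.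

Step 13. Discrimination between the neopentyl primary C20 alcohol and the secondary allylic C7 alcohol may be poor, leading to over-acetylation. The fallback makes over-acetylation the plan and removes the allylic acetate reductively. It sets out from diol 18 and comes back at 22, so it replaces step 14 as well. Ac2O, DMAP and pyridine give the 7β,20-diacetate F9. With Pd(OAc)2, PBu3 and HCO2NH4 in dioxane at 100 °C, zerovalent palladium should ionise the allylic C7 acetate from the α face. Formate then transfers hydride from the metal to the more substituted allyl terminus C9 on that same face, giving the C7=C8 alkene with 9α-H, that is 22, while the C20 acetate stays in place.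

Further compounds
F1 | step 11 | (6R)-6-methyl-6-(triethylsilyloxy)octa-1,7-dien-3-ol | C=C[C@](C)(O[Si](CC)(CC)CC)CCC(O)C=C
F2 | step 11 | (6R)-6-methyl-6-(triethylsilyloxy)octa-1,7-dien-3-one | C=C[C@](C)(O[Si](CC)(CC)CC)CCC(=O)C=C
F3 | step 11 | (6R)-2-iodo-6-methyl-6-(triethylsilyloxy)octa-1,7-dien-3-one | C=C[C@](C)(O[Si](CC)(CC)CC)CCC(=O)C(I)=C
F4 | step 11 | methyl 2-{[(4R,5S)-2,2-dimethyl-5-(2-methylbut-3-en-2-yl)-1,3-dioxolan-4-yl]methyl}-3-hydroxy-3-(1-iodoethenyl)-6-methyl-6-(triethylsilyloxy)oct-7-enoate (6R) | COC(=O)C(C[C@H]1OC(C)(C)O[C@H]1C(C)(C)C=C)C(O)(C(I)=C)CC[C@@](C)(O[Si](CC)(CC)CC)C=C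
F5 | step 11 | methyl 2-{[(4R,5S)-2,2-dimethyl-5-(2-methylbut-3-en-2-yl)-1,3-dioxolan-4-yl]methyl}-4-iodo-3-[(3R)-3-methyl-3-(triethylsilyloxy)pent-4-en-1-yl]-5-oxopent-3-enoate | COC(=O)C(C[C@H]1OC(C)(C)O[C@H]1C(C)(C)C=C)C(CC[C@@](C)(O[Si](CC)(CC)CC)C=C)=C(I)C=O
F6 | step 11 | 3-{[(4R,5S)-2,2-dimethyl-5-(2-methylbut-3-en-2-yl)-1,3-dioxolan-4-yl]methyl}-5-iodo-4-[(3R)-3-methyl-3-(triethylsilyloxy)pent-4-en-1-yl]-2H-pyran-2-one | C=CC(C)(C)[C@@H]1OC(C)(C)O[C@@H]1CC2=C(CC[C@@](C)(O[Si](CC)(CC)CC)C=C)C(I)=COC2=O
F7 | step 11 | 8-iodo-17-nor analogue of 17 (iodine on C8 in place of the methyl group) | C=C[C@](C)(O[Si](CC)(CC)CC)CCC1=C(I)[C@@H]3C[C@H]2C(C)(C)[C@@H]4OC(C)(C)O[C@@H]4C[C@]12C(=O)O3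
F8 | step 8 | methyl 2-bromo-3-[(4R,5S)-2,2-dimethyl-5-(2-methylbut-3-en-2-yl)-1,3-dioxolan-4-yl]propanoate | COC(=O)C(Br)C[C@H]1OC(C)(C)O[C@H]1C(C)(C)C=C
F9 | step 13 | 2α,3α-(isopropylidenedioxy)-13R-(triethylsilyloxy)-5α-labda-8,14-diene-7β,20-diyl diacetate | C=C[C@](C)(O[Si](CC)(CC)CC)CCC1=C(C)[C@@H](OC(C)=O)C[C@H]2C(C)(C)[C@@H]3OC(C)(C)O[C@@H]3C[C@]12COC(C)=O
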